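## Retrosynthetic overview

1. The target comes from desilylation and a Mitsunobu esterification (3-methylbut-2-enoic acid, inversion at C8) of an erythro 6,7-epoxy-8-ol, itself made by hydroxyl-directed epoxidation of C6=C7 in the 11-membered dienol.
2. The dienol comes from CBS reduction of a cross-conjugated macrocyclic dienone that already carries the C3 hydroxymethyl group.
3. Key step: a 1,11-cyclization of an oxidized geranylgeranyl-type chain. An allylic C–O bond at C1–C3 (vinyl epoxide) is ionized to a π-allylpalladium unit, and the C10=C11 π-bond of a C8 dienolate captures it. One step forms C1–C11, the quaternary C11 center, the (E)-C9=C10 alkene and the free CH2OH.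
4. The open-chain ketone comes from an α-selective allylbarium coupling (C8–C9) of a myrcene-derived vinyl-epoxide enal (C1–C8) with a geranyl chloride carrying the C14 carbinol (C9–C16, from geranyl acetate).
5. Ring order: the carbocycle first (step 9), the oxirane second (step 12), as in the presumed biosynthesis.

Numbering used in the text is geranylgeranyl numbering: C1 = ring CH2 next to the quaternary carbon, C3 = carbon bearing CH2OH, C6/C7 = oxirane carbons, C8 = ester carbinol, C9=C10 = disubstituted alkene, C11 = quaternary carbon, C14 = side-chain carbinol. The target is (6S,7R,8R,11S,14R).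

In step 9 the ligand enantiomer is the one that gives the (11S) ring; one calibration run settles the choice.

## Route

Step 1
Reactants: 1 β-myrcene
Product: 3 (2E)-2-methyl-6-methylideneocta-2,7-dienal, via (E)-myrcen-8-ol 2 (not isolated)
Conditions: SeO2 (cat.), t-BuOOH, CH2Cl2, rt; filter; then MnO2, CH2Cl2, rt
Reagents that add atoms: selenium dioxide, O=[Se]=O (catalytic oxygen carrier); tert-butyl hydroperoxide, CC(C)(C)OO (terminal oxidant)
Why: Riley allylic oxidation (ene reaction, then [2,3]-shift) at the trisubstituted alkene oxidizes only the (E)-methyl group, and MnO2 converges the allylic alcohol and any aldehyde already present to the (E)-enal, whose conjugation deactivates C6=C7 for step 2.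

Step 2
Reactants: 3 (2E)-2-methyl-6-methylideneocta-2,7-dienal
Product: 4 (2E)-5-(2-ethenyloxiran-2-yl)-2-methylpent-2-enal (racemic at the oxirane carbon)
Conditions: mCPBA (1.0 equiv), CH2Cl2/aq. NaHCO3, 0 °C
Reagents that add atoms: 3-chloroperoxybenzoic acid, OOC(=O)c1cccc(Cl)c1
Why: Prilezhaev epoxidation prefers the more electron-rich 1,1-disubstituted alkene of the diene over the vinyl group and the deactivated enal alkene; the new center is left racemic because it becomes sp2 in step 9.

Step 3
Reactants: 5 geranyl acetate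
Product: 6 (2E)-5-[(2R)-3,3-dimethyloxiran-2-yl]-3-methylpent-2-en-1-yl acetate
Conditions: Shi ketone from D-fructose (1,2:4,5-di-O-isopropylidene-β-D-erythro-2,3-hexodiulo-2,6-pyranose, 30 mol%), Oxone (2KHSO5·KHSO4·K2SO4), K2CO3 buffer, Bu4NHSO4, MeCN/CH2(OMe)2/H2O, 0 °C
Reagents that add atoms: potassium peroxymonosulfate KHSO5, [K+].[O-]S(=O)(=O)OO
Why: Shi asymmetric epoxidation (chiral dioxirane, spiro transition state) attacks only the distal trisubstituted alkene, since the 2,3-alkene is deactivated by the allylic acetate, and sets C14 as (R).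

Step 4
Reactants: 6 (2E)-5-[(2R)-3,3-dimethyloxiran-2-yl]-3-methylpent-2-en-1-yl acetate
Product: 7 (2E,6R)-6-[(tert-butyldimethylsilyl)oxy]-3,7-dimethylocta-2,7-dien-1-yl acetate
Conditions: TBSOTf, DBU, toluene, −78 °C to rt
Reagents that add atoms: tert-butyldimethylsilyl triflate, CC(C)(C)[Si](C)(C)OS(=O)(=O)C(F)(F)F
Why: Noyori-type isomerization of an epoxide to an allyl silyl ether: O-silylation opens the oxirane at the tertiary C15–O bond and DBU removes a methyl proton, so the isopropenyl carbinol appears already protected and C14 keeps its configuration because its C–O bond is not broken.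

Step 5
Reactants: 7 (2E,6R)-6-[(tert-butyldimethylsilyl)oxy]-3,7-dimethylocta-2,7-dien-1-yl acetate
Product: 8 (2E,6R)-6-[(tert-butyldimethylsilyl)oxy]-3,7-dimethylocta-2,7-dien-1-ol
Conditions: K2CO3 (cat.), MeOH, 0 °C to rt
Reagents that add atoms: none
Why: Base-catalyzed transesterification removes the acetate while the secondary silyl ether is stable.

Step 6
Reactants: 8 (2E,6R)-6-[(tert-butyldimethylsilyl)oxy]-3,7-dimethylocta-2,7-dien-1-ol
Product: 9 tert-butyl{[(3R,6E)-8-chloro-2,6-dimethylocta-1,6-dien-3-yl]oxy}dimethylsilane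
Conditions: N-chlorosuccinimide, Me2S, CH2Cl2, −20 to 0 °C
Reagents that add atoms: N-chlorosuccinimide, O=C1CCC(=O)N1Cl
Why: Corey–Kim chlorination displaces the alkoxysulfonium ion of the primary allylic alcohol by SN2 without allylic transposition or loss of the (E) geometry.

Step 7
Reactants: 9 tert-butyl{[(3R,6E)-8-chloro-2,6-dimethylocta-1,6-dien-3-yl]oxy}dimethylsilane; 4 (2E)-5-(2-ethenyloxiran-2-yl)-2-methylpent-2-enal
Product: 11 (3E,7E,11R)-11-[(tert-butyldimethylsilyl)oxy]-1-(2-ethenyloxiran-2-yl)-4,8,12-trimethyltrideca-3,7,12-trien-5-ol, via allylbarium chloride 10 (not isolated)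
Conditions: activated Ba (from BaI2 and lithium biphenylide), THF, −78 °C; then 4, −78 °C; aq. NH4Cl
Reagents that add atoms: none
Why: Allylbarium reagents (Yamamoto allylation) add 1,2 to aldehydes at their α-carbon with retention of the (E) geometry, which joins C8 to C9 while the vinyl epoxide survives at −78 °C; the C8 carbinol and the oxirane carbon are mixtures that are erased in steps 8 and 9.

Step 8
Reactants: 11 (3E,7E,11R)-11-[(tert-butyldimethylsilyl)oxy]-1-(2-ethenyloxiran-2-yl)-4,8,12-trimethyltrideca-3,7,12-trien-5-ol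
Product: 12 (3E,7E,11R)-11-[(tert-butyldimethylsilyl)oxy]-1-(2-ethenyloxiran-2-yl)-4,8,12-trimethyltrideca-3,7,12-trien-5-one
Conditions: MnO2 (activated, excess), CH2Cl2, rt
Reagents that add atoms: none
Why: Neutral MnO2 oxidation of the allylic secondary alcohol gives the β,γ-unsaturated enone without acid that would open the vinyl epoxide; isomerization to the conjugated dienone would be harmless because both give the same dienolate.

Step 9
Reactants: 12 (3E,7E,11R)-11-[(tert-butyldimethylsilyl)oxy]-1-(2-ethenyloxiran-2-yl)-4,8,12-trimethyltrideca-3,7,12-trien-5-one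
Product: 13 (2E,6E,9S,10E)-9-[(3R)-3-[(tert-butyldimethylsilyl)oxy]-4-methylpent-4-en-1-yl]-6-(hydroxymethyl)-2,9-dimethylcycloundeca-2,6,10-trien-1-one
Conditions: Pd2(dba)3·CHCl3 (5 mol%), DACH-phenyl Trost ligand [N,N′-(trans-cyclohexane-1,2-diyl)bis(2-(diphenylphosphino)benzamide), 15 mol%] of the required handedness, degassed THF, 50 °C, slow addition to 0.002 M
Reagents that add atoms: none
Why: Proposed new method: zerovalent palladium ionizes the allylic C–O bond of the vinyl epoxide to a π-allylpalladium alkoxide (the laboratory counterpart of diphosphate ionization at C1), the alkoxide removes a C9 proton, and the zwitterionic C8 dienolate closes onto C1 through its γ-carbon C11 in a vinylogous intramolecular Tsuji–Trost alkylation, whose closest known relatives are the neutral vinyl-epoxide Tsuji–Trost macrocyclizations of carbon acids and the asymmetric allylic alkylations of prochiral enolates with this ligand class; the two (E)-alkenes of the tether make every other closure (C9 to C1, nine-membered; attack at C3, seven- or nine-membered) a strained trans-cycloalkene, the chain sits anti on the allyl unit so that C2=C3 forms ring-cis with the CH2OH set free, the s-trans dienolate gives the (E)-C9=C10 enone, and the chiral pocket of the ligand selects the face of C11 and so sets the quaternary (11S) center.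

Step 10
Reactants: 13 (2E,6E,9S,10E)-9-[(3R)-3-[(tert-butyldimethylsilyl)oxy]-4-methylpent-4-en-1-yl]-6-(hydroxymethyl)-2,9-dimethylcycloundeca-2,6,10-trien-1-one
Product: 14 (2E,6E,9S,10E)-9-[(3R)-3-[(tert-butyldimethylsilyl)oxy]-4-methylpent-4-en-1-yl]-6-{[(tert-butyldimethylsilyl)oxy]methyl}-2,9-dimethylcycloundeca-2,6,10-trien-1-one
Conditions: TBSCl, imidazole, DMF, 0 °C to rt
Reagents that add atoms: tert-butyldimethylsilyl chloride, CC(C)(C)[Si](C)(C)Cl
Why: Standard silylation of the primary allylic alcohol, so that only the C8 hydroxyl can direct the epoxidation and enter the Mitsunobu reaction.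

Step 11
Reactants: 14 (2E,6E,9S,10E)-9-[(3R)-3-[(tert-butyldimethylsilyl)oxy]-4-methylpent-4-en-1-yl]-6-{[(tert-butyldimethylsilyl)oxy]methyl}-2,9-dimethylcycloundeca-2,6,10-trien-1-one
Product: 15 (1S,2E,6E,9S,10E)-9-[(3R)-3-[(tert-butyldimethylsilyl)oxy]-4-methylpent-4-en-1-yl]-6-{[(tert-butyldimethylsilyl)oxy]methyl}-2,9-dimethylcycloundeca-2,6,10-trien-1-ol
Conditions: (R)-2-methyl-CBS-oxazaborolidine [(R)-1-methyl-3,3-diphenyl-tetrahydro-1H,3H-pyrrolo[1,2-c][1,3,2]oxazaborole, 30 mol%], catecholborane, toluene, −78 °C
Reagents that add atoms: none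
Why: Corey–Bakshi–Shibata reduction gives clean 1,2-reduction of the cross-conjugated dienone; with the α-methyl-substituted alkenyl group (C7 side) as the large substituent, the (R)-catalyst delivers hydride to give the (8S) alcohol.

Step 12
Reactants: 15 (1S,2E,6E,9S,10E)-9-[(3R)-3-[(tert-butyldimethylsilyl)oxy]-4-methylpent-4-en-1-yl]-6-{[(tert-butyldimethylsilyl)oxy]methyl}-2,9-dimethylcycloundeca-2,6,10-trien-1-ol
Product: 16 erythro 6,7-epoxide of 15 (8S; oxirane on the face found in the target)
Conditions: VO(acac)2 (5 mol%), t-BuOOH (anhydrous, 1.5 equiv), CH2Cl2, 0 °C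
Reagents that add atoms: tert-butyl hydroperoxide, CC(C)(C)OO
Why: Hydroxyl-directed vanadium epoxidation (Sharpless–Michaelson) reacts only at an alkene next to a free OH and prefers the trisubstituted C6=C7 over the disubstituted C9=C10; with a methyl on C7 the A(1,2)-strain transition state (OH on the attacked peripheral face, ring carbon C9 on the far face) gives the erythro epoxy alcohol, which for the (8S) alcohol is the oxirane configuration of the target.

Step 13
Reactants: 16 erythro 6,7-epoxide of 15; 17 3-methylbut-2-enoic acid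
Product: 18 bis(tert-butyldimethylsilyl) ether of the target (C14–O and CH2–O silylated; C8 (R) 3-methylbut-2-enoate)
Conditions: PPh3, DIAD, toluene, 0 °C to rt
Reagents that add atoms: none
Why: Mitsunobu esterification displaces the activated C8 oxygen by the carboxylate with SN2 inversion, which turns the erythro (8S) alcohol into the threo (8R) ester in the same step that installs the acyl group; SN2′ attack at C10 is blocked by the adjacent quaternary C11.

Step 14
Reactants: 18 bis(tert-butyldimethylsilyl) ether of the target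
Product: 19 target, CNP0309478.2
Conditions: Bu4NF, AcOH (1:1), THF, 0 °C to rt
Reagents that add atoms: none
Why: Fluoride-mediated desilylation removes both silyl ethers, and buffering with acetic acid keeps the oxirane and the ester intact.

## Compound list

1 | β-myrcene (7-methyl-3-methylideneocta-1,6-diene) | C=CC(=C)CCC=C(C)C | starting material
2 | (2E)-2-methyl-6-methylideneocta-2,7-dien-1-ol ((E)-myrcen-8-ol) | OC/C(C)=C/CCC(=C)C=C | intermediate
3 | (2E)-2-methyl-6-methylideneocta-2,7-dienal | O=C/C(C)=C/CCC(=C)C=C | intermediate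
4 | (2E)-5-(2-ethenyloxiran-2-yl)-2-methylpent-2-enal, racemic at the oxirane carbon | O=C/C(C)=C/CCC1(C=C)CO1 | intermediate
5 | geranyl acetate ((2E)-3,7-dimethylocta-2,6-dien-1-yl acetate) | CC(=O)OC/C=C(\C)CCC=C(C)C | starting material
6 | (2E)-5-[(2R)-3,3-dimethyloxiran-2-yl]-3-methylpent-2-en-1-yl acetate | CC(=O)OC/C=C(\C)CC[C@H]1OC1(C)C | intermediate
7 | (2E,6R)-6-[(tert-butyldimethylsilyl)oxy]-3,7-dimethylocta-2,7-dien-1-yl acetate | CC(=O)OC/C=C(\C)CC[C@@H](O[Si](C)(C)C(C)(C)C)C(C)=C | intermediate
8 | (2E,6R)-6-[(tert-butyldimethylsilyl)oxy]-3,7-dimethylocta-2,7-dien-1-ol | OC/C=C(\C)CC[C@@H](O[Si](C)(C)C(C)(C)C)C(C)=C | intermediate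
9 | tert-butyl{[(3R,6E)-8-chloro-2,6-dimethylocta-1,6-dien-3-yl]oxy}dimethylsilane | ClC/C=C(\C)CC[C@@H](O[Si](C)(C)C(C)(C)C)C(C)=C | intermediate
10 | allylbarium chloride derived from 9 | Cl[Ba]C/C=C(\C)CC[C@@H](O[Si](C)(C)C(C)(C)C)C(C)=C | intermediate
11 | (3E,7E,11R)-11-[(tert-butyldimethylsilyl)oxy]-1-(2-ethenyloxiran-2-yl)-4,8,12-trimethyltrideca-3,7,12-trien-5-ol, mixture at C5 and at the oxirane carbon | C=CC1(CO1)CC/C=C(\C)C(O)C/C=C(\C)CC[C@@H](O[Si](C)(C)C(C)(C)C)C(C)=C | intermediate
12 | (3E,7E,11R)-11-[(tert-butyldimethylsilyl)oxy]-1-(2-ethenyloxiran-2-yl)-4,8,12-trimethyltrideca-3,7,12-trien-5-one, mixture at the oxirane carbon | C=CC1(CO1)CC/C=C(\C)C(=O)C/C=C(\C)CC[C@@H](O[Si](C)(C)C(C)(C)C)C(C)=C | intermediate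
13 | (2E,6E,9S,10E)-9-[(3R)-3-[(tert-butyldimethylsilyl)oxy]-4-methylpent-4-en-1-yl]-6-(hydroxymethyl)-2,9-dimethylcycloundeca-2,6,10-trien-1-one (the 6,7-alkene has its two ring bonds cis) | C=C(C)[C@H](O[Si](C)(C)C(C)(C)C)CC[C@]1(C)/C=C/C(=O)/C(C)=C/CC/C(CO)=C\C1 | intermediate
14 | primary tert-butyldimethylsilyl ether of 13 | C=C(C)[C@H](O[Si](C)(C)C(C)(C)C)CC[C@]1(C)/C=C/C(=O)/C(C)=C/CC/C(CO[Si](C)(C)C(C)(C)C)=C\C1 | intermediate
15 | (1S,2E,6E,9S,10E)-dienol from 14 (C8 S in geranylgeranyl numbering) | C=C(C)[C@H](O[Si](C)(C)C(C)(C)C)CC[C@]1(C)/C=C/[C@H](O)/C(C)=C/CC/C(CO[Si](C)(C)C(C)(C)C)=C\C1 | intermediate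
16 | erythro 6,7-epoxide of 15: trans-oxirane at C6/C7 placed as in the target, C8–OH (S), opposite to the C8–O of the target | C=C(C)[C@H](O[Si](C)(C)C(C)(C)C)CC[C@]1(C)/C=C/[C@H](O)[C@]2(C)O[C@H]2CC/C(CO[Si](C)(C)C(C)(C)C)=C\C1 | intermediate
17 | 3-methylbut-2-enoic acid (senecioic acid) | CC(C)=CC(=O)O | starting material
18 | bis(tert-butyldimethylsilyl) ether of the target, (6S,7R,8R,11S,14R) | C=C(C)[C@H](O[Si](C)(C)C(C)(C)C)CC[C@]1(C)/C=C/[C@@H](OC(=O)C=C(C)C)[C@]2(C)O[C@H]2CC/C(CO[Si](C)(C)C(C)(C)C)=C\C1 | intermediate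
19 | CNP0309478.2, (6S,7R,8R,11S,14R) | C=C(C)[C@H](O)CC[C@]1(C)/C=C/[C@@H](OC(=O)C=C(C)C)[C@]2(C)O[C@H]2CC/C(CO)=C\C1 | target

## Step count and risks

Total step count: 14 (steps 1–2 make 4, steps 3–6 make 9, steps 7–14 follow the union).
Longest linear sequence: 12 steps (5 to 19, steps 3–14).

The three steps most likely to fail:

**Step 9 (macrocyclization).** The risks are that the π-allylpalladium alkoxide loses a proton to a dienol instead of cyclizing, that the dienolate reacts at C9 or oxygen, and that the ligand gives poor selectivity at C11. The fallback sets out from 12 and comes back at 14. Compound 12 is O-silylated through its potassium dienolate (KN(SiMe3)2, TBSCl, THF, −78 °C) to the tert-butyldimethylsilyl dienol ether F1. Slow addition of F1 to catalytic TBSOTf with 2,6-di-tert-butylpyridine in CH2Cl2 at −78 °C (0.002 M) opens the vinyl epoxide to a silyloxy allyl cation, which the γ-carbon C11 of the dienol ether captures at C1 (vinylogous Mukaiyama-type cation–olefin cyclization). The silyl group released from the C8 oxocarbenium ion carries the chain, so 14 forms directly. Without a chiral ligand 14 comes with its C11 epimer; the two are diastereomers because C14 is fixed and are separated by chromatography.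

**Step 11 (CBS reduction).** The risk is that the ring conformation overrides the catalyst, or that the two alkenyl groups are not differentiated. The fallback sets out from 14 and comes back at 16. Luche reduction (NaBH4, CeCl3·7H2O, MeOH, −40 °C) gives 15 together with its C8 epimer, the (8R)-dienol F2. The mixture is treated with Ti(OiPr)4, L-(+)-diisopropyl tartrate and t-BuOOH (4 Å sieves, CH2Cl2, −20 °C). Only the (8S) alcohol 15 is epoxidized (matched Sharpless kinetic resolution, erythro, same oxirane face), giving 16. Unreacted F2 is separated and oxidized back to 14 with MnO2 for recycling.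

**Step 13 (Mitsunobu esterification).** The risk is that the carbinol, flanked by a fully substituted oxirane carbon, reacts slowly or eliminates. The fallback sets out from 16 and comes back at 18. MnO2 oxidizes 16 to the epoxy enone F3. Reagent-controlled reduction with (S)-2-methyl-CBS-oxazaborolidine and catecholborane (toluene, −78 °C; the quaternary oxirane carbon acts as the large group) gives the (8R) threo epoxy alcohol F4. Yamaguchi esterification of F4 with 17 (2,4,6-trichlorobenzoyl chloride, Et3N, DMAP, toluene) then gives 18 with retention.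

## Further compounds

F1 | step 9 | tert-butyldimethylsilyl dienol ether of 12 (C8 siloxy 8,10-diene, vinyl epoxide intact) | C=CC1(CO1)CC/C=C(\C)C(/O[Si](C)(C)C(C)(C)C)=C/C=C(\C)CC[C@@H](O[Si](C)(C)C(C)(C)C)C(C)=C
F2 | step 11 | (8R)-dienol, C8 epimer of 15 | C=C(C)[C@H](O[Si](C)(C)C(C)(C)C)CC[C@]1(C)/C=C/[C@@H](O)/C(C)=C/CC/C(CO[Si](C)(C)C(C)(C)C)=C\C1
F3 | step 13 | epoxy enone from 16 (C8 ketone, oxirane as in the target) | C=C(C)[C@H](O[Si](C)(C)C(C)(C)C)CC[C@]1(C)/C=C/C(=O)[C@]2(C)O[C@H]2CC/C(CO[Si](C)(C)C(C)(C)C)=C\C1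
F4 | step 13 | (8R) threo epoxy alcohol, C8 epimer of 16 | C=C(C)[C@H](O[Si](C)(C)C(C)(C)C)CC[C@]1(C)/C=C/[C@@H](O)[C@]2(C)O[C@H]2CC/C(CO[Si](C)(C)C(C)(C)C)=C\C1
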